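- The 3.4% of substrate left in the teal flask at 20.0 h was my way in to the share in the blue flask at 25 h.

| flask | substrate | remark | time |
|---|---|---|---|
| blue | 0.80 M | the very flask that is asked about, followed so far |  |
| teal | 0.54 M | run made earlier |  |
| flask | 0.80 M |  | 25 h |

| run | time / h | side product A / % | target / % | substrate / % |
|---|---|---|---|---|
| blue | 0.333 | 2.4 | 0.8 | 65.5 |
| blue | 0.500 | 3.7 | 2.0 | 58.8 |
| blue | 0.833 | 6.0 | 1.2 | 51.9 |
| blue | 1.33 | 9.3 | 1.6 | 45.2 |
| blue | 2.00 | 12.5 | 1.6 | 40.8 |
| blue | 3.00 | 17.0 | 1.6 | 33.5 |
| blue | 5.00 | 23.9 | 1.4 | 25.7 |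
| teal | 1.00 | 6.2 | 2.7 | 48.2 |
| teal | 2.50 | 14.0 | 1.7 | 36.4 |
| teal | 5.00 | 23.6 | 1.4 | 26.0 |
| teal | 8.00 | 32.0 | 1.3 | 16.5 |
| teal | 10.0 | 35.1 | 1.3 | 12.3 |
| teal | 15.0 | 40.6 | 0.4 | 7.0 |
| teal | 20.0 | 42.5 | 0.3 | 3.4 |

(standard deviation of a reading: 0.5 percentage points)

* share of side product A in side product A plus target at 15 min
* share of side product A in side product A plus target at 2.5 h
* share of side product A in side product A plus target at 25 h
* which of side product A and target there is more of at 25 h



- At 5.00 h, side product A stood at 23.9% in the blue flask and 23.6% in the teal flask, so I let the teal percentages stand in for the blue flask late on.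
- I took two extremes, using the teal side product A at 20.0 h: if target stayed frozen at its 1.3% of 10.0 h, the share at 25 h came to 97.0%, and if target vanished as it formed, to 100%.
- The teal flask lay nearer the second extreme, since target fell to 0.3% as substrate fell from 12.3% to 3.4%, which looked like a quasi-steady state, so I defined the holding ratio, c(target)/c(substrate) in the last two teal readings, 0.0673, a rough reading given the scatter of 0.5 percentage points.
- Between the teal readings at 10.0 h and 20.0 h, substrate halved every 5.39 h, and carried on to 25 h this gave me an estimate of 1.79%, so with the teal side product A of 20.0 h my estimated share for the blue flask was 99.7%.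
- The forecast judged that “concentration hardly matters” and gave 61%, 90% and 99.3% (range 98% to 99.9%), with side product A ahead; my last share stood above its value, inside that range.
- The blue flask gave 61.8%, 90.1% and 99.9%, with side product A ahead at 44.0% against 0.0633% of target, so the forecast held within its tolerance.

    intermediate B → side product A (k = 1.80 × 10⁻⁴ s⁻¹)
    substrate ⇌ intermediate A (K = 0.580, k = 2.40 × 10⁻⁴ s⁻¹)
    substrate ⇌ intermediate B (K = 0.190, k = 0.00120 s⁻¹)
    substrate → target (k = 2.20 × 10⁻⁵ s⁻¹)
    target → over-reaction product (k = 5.50 × 10⁻⁴ s⁻¹)
    intermediate B → side product B (k = 9.70 × 10⁻⁵ s⁻¹)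

- In the blue flask, target was a passing stage on the way to over-reaction product, which stood at 29.5% at 25 h: the run without that turning ended at a share of 59.8% at that time instead of 99.9%. The holding ratio on the 1.47% of substrate in the blue flask at 25 h gave a share of 99.8%.
- In the neighbour flask with 0.48 M of substrate, the holding ratio on 1.5% of substrate and 44.0% of side product A at 25 h gave 99.8%, and the computed share there at that time was 99.9%.

The data stem from a simulated flask from invented constants; noise was put on by code.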